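The numbers were drawn at random within sensible limits.

The constants give balances, 170 M⁻¹ for L.E, 2.2 M⁻¹ for Z and 22 M⁻¹ for L.Q, and one rate constant, 2.3 M⁻¹ s⁻¹, for the step in which X and L give E and Q.

    L + E ⇌ L.E, settled at all times (K1 = 170 M⁻¹)
    X + L → E + Q (k2 = 2.3 M⁻¹ s⁻¹)
    L + E ⇌ Z, settled at all times (K3 = 2.2 M⁻¹)
    L + Q ⇌ L.Q, settled at all times (K4 = 22 M⁻¹)

X 0.10 M; time 1.0 min

* the equivalents of L at which the part of the X that has reacted at 1.0 min is just 95%

- what is said of Q includes L.Q
- what is said of E includes Z
- the amount of L is what is sought; it is there from the start
- run time (flask): 1.0 min

I build a ladder from these. The balances stand on the fastest rung, so at each instant L is shared among free L, L.E, Z and L.Q. The reciprocal constants give the free L at which a partner is as much bound as unbound: 0.005882 M for E through L.E, far less than the 0.10 M of X, and 0.0455 M for Q, also less, while for Z it is 0.455 M, more than that charge. The next rung is the time of the step at the charge of X, 4.35 s, far shorter than the run of 1.0 min.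

X is lost at the rate constant times free L times X, and free L changes during the run, so the logarithm of X charged over X left equals the rate constant times the time integral of free L, which gives my rule in terms of the time-averaged free L. The required mean free L is the logarithm of X charged over X left, divided by the rate constant and the time, here 0.0217 M. If free L stays at that mean to the end, the balances hold 0.106 M of L, the step has consumed 0.0950 M, and the charge comes to 2.22 equivalents. Free L falls during the run, so I hold this figure as high.

The forecast differs from mine: 1.05 equiv, within 0.95 equiv to 1.2 equiv, with the ground that “Each E formed ties up nearly one L”.

The flask needs 1.86 equiv, above the forecast's range and below my figure. At 1.00 min, 5.87% of the charged L is still free, or 0.0109 M, less than the required mean. In a second flask, a quarter more L reaches 99.1%, and the same rule puts its mean free L at 0.0344 M, which is 1.59 times the mean of the first flask.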